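A small charge of catalyst, 20 µM against 10 mM of starting material, has to compete with a side reaction that needs no catalyst.

    starting material + free catalyst → catalyst intermediate A (k1 = 3100 L mol⁻¹ s⁻¹, Ea1 = 42.0 kJ mol⁻¹)
    catalyst intermediate A → catalyst intermediate B (k2 = 64 s⁻¹, Ea2 = 78.0 kJ mol⁻¹)
    reagent + catalyst intermediate B ⇌ catalyst intermediate C (K3 = 170 L mol⁻¹, k3 = 32000 L mol⁻¹ s⁻¹, Ea3 = 27.0 kJ mol⁻¹, ΔH3 = −32.0 kJ mol⁻¹)
    catalyst intermediate C → released group + catalyst intermediate D (k4 = 66 s⁻¹, Ea4 = 73.0 kJ mol⁻¹)
    catalyst intermediate D → free catalyst + target (k5 = 75 s⁻¹, Ea5 = 77.0 kJ mol⁻¹)
    2 starting material → self-condensation product (k6 = 18 L mol⁻¹ s⁻¹, Ea6 = 50.0 kJ mol⁻¹)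
    (constants at 80 °C)

| flask | starting material | reagent | free catalyst | temperature | time | remark |
|---|---|---|---|---|---|---|
| theta | 10 mM | 15.0 mM (fed, over 4.0 s) | 20 µM | 80 °C | 20 s | all else is in the flask from the start; the feed brings no volume worth counting |
| zeta | 10 mM | 15.0 mM (fed, over 15 s) | 20 µM | 80 °C | 20 s | all else is in the flask from the start; the feed brings no volume worth counting |
| eta | 10 mM (fed, over 15 s) | 15.0 mM | 20 µM | 80 °C | 20 s | all else is in the flask from the start; the feed brings no volume worth counting |
| alpha | 10 mM | 15.0 mM | 20 µM | 80 °C | 20 s | everything together at the start |
| beta | 10 mM (fed, over 15 s) | 15.0 mM | 20 µM |  | 20 s | the addition at 50 °C, then warmed to 80 °C; the feed brings no volume worth counting |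

- percent here means starting material units held: one self-condensation product counts as two
- where a step has two of a species, its rate is k times that concentration squared, and two are used at each turn
- at 80 °C the constants are as listed, elsewhere as the activation energies and enthalpies make them

1. which flask leads in amount of target, in percent of the starting material charged ("all alike" within 1.5 percentage points) (theta / zeta / eta / alpha / beta / all alike)
2. how much target is there at the end, in percent of the starting material charged: theta
3. how much target is there at the end, in percent of the starting material charged: zeta
4. how much target is there at the end, in percent of the starting material charged: eta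
5. how much target is there at the end, in percent of the starting material charged: alpha
6. how much target is there at the end, in percent of the starting material charged: beta

Two colleagues disagree before anything is run. The first holds the speed view. Starting material enters the cycle at its first step, whose rate rises with [starting material], so she wants as much of it in the flask as possible from the first moment. In alpha each free catalyst is captured with a frequency of 31.0 s⁻¹ at the start, and a feed that keeps [starting material] low slows this capture, so she expects alpha to lead.

The second holds the dilution view. At the full charge and with the catalyst free, self-condensation consumes 3.60 mM s⁻¹ of starting material while capture takes 0.620 mM s⁻¹. Self-condensation is the larger by a factor of 5.81, so he wants the starting material fed in.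

My own reckoning puts both views on one scale of powers of ten. With [free catalyst] held, diluting by one decade lowers capture, which goes with [starting material], by one decade, and lowers self-condensation, which goes with the square of [starting material], by two. These two lines cross at the crossover concentration, the [starting material] at which both losses are equal: the rate constant of capture times [free catalyst], divided by 2 times the rate constant of self-condensation, which is 1.72 mM with the catalyst charge free. Crossover over [starting material] is the selectivity factor of capture against self-condensation. Below the crossover, capture is the larger of the two losses, and that is the region where the speed view is right.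

Alpha starts 0.764 decades above the crossover, so capture gets 14.7% of what is being consumed at that moment. In eta the feed brings 0.667 mM s⁻¹, and the level at which the two losses together balance it is 3.53 mM. Counted in decades from the crossover, that level stands at 0.311, less than alpha's start, and there capture gets a larger share than in alpha, 32.8%. I therefore side with dilution and expect eta ahead of alpha. This reckoning takes the catalyst as free and sets a start against a plateau, so it gives an order and no final percentages.

The forecast takes the second side too, saying that “feeding the starting material to keep it dilute wins”. It names eta as leader with 22.5%, then alpha 19.3%, theta 18.7%, zeta 17.3% and beta 11%.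

The simulation puts eta first with 22.4%, then alpha 19.5%, theta 18.3%, zeta 16.1% and beta 11.1%, so the dilution view stands. At 20.0 s eta still held 18.7% of its starting material, and at 200 s its target reached 34.5%. With 76.2% of the catalyst free at 20.0 s, eta's crossover reads 1.31 mM, and its remaining 1.87 mM lies 0.154 decades above. In the neighbour like eta but charged with 40 mM, 66.7% free gives a crossover of 1.15 mM, and its remaining 2.92 mM lies 0.405 decades above, and that neighbour's target ended at 9.33% of its own charge of starting material.

(All constants come from no measurement, and the outcome is calculated.)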